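Assumption: the structure carries no descriptor for the C4–C1' biaryl axis, so the racemic biaryl is taken as the goal and no step is asked to control the axis.

Locants: half A is C1–C8a (ring A1 = C1–C4, C4a, C8a; ring A2 = C4a–C8a). Half B is C1'–C8a', with C1' bonded to C4. ArB = 4,6-bis(benzyloxy)-5-methoxy-2-methylnaphthalen-1-yl, the protected half B.

## The problem

The target joins two different naphthalenes, half A (1-methoxy-6-methylnaphthalene-3,8-diol) and half B (5'-methoxy-2'-methylnaphthalene-4',6'-diol), through the C4–C1' bond. This bond is flanked by four ortho substituents (C3–OH, C4a, C2'–CH3, C8a'). There is no sp3 stereocentre and the axis is the only stereogenic element, so nothing has to be controlled. Every intermediate with a saturated ring A2 will, however, be a mixture of diastereomers that converge later. The real difficulties are steric and regiochemical. A tetra-ortho-substituted bond between two finished naphthalenes is unattractive to forge, and each half carries a methyl ether peri to a free hydroxyl (C1–OMe/C8–OH, C5'–OMe/C4'–OH), so similar oxygens must be told apart. The four free phenols sit on electron-rich naphthalenes that oxidise easily and tolerate neither strong oxidants nor ether-cleaving Lewis acids, so they must be unmasked last, under neutral conditions. The enabling feature is ring A1: its oxygens at C1 and C3 are meta to each other and C1 is peri to the oxygen at C8. This is the pattern left by a 3,5-dioxoalkanoate chain (C1 ester, C3 ketone, C4 bearing half B) that has condensed onto the α-carbon of a ring ketone. If ring A2 is held as a 5-methylcyclohex-2-enone with C8 as carbonyl, C8a is its only nucleophilic sp2 carbon. The C1–C8a bond can then be closed without regiochemical choice, C1–OH emerges chelated and distinct from C3–OH, and the biaryl bond is made earlier as an sp3–sp2 bond at C4. The mirror symmetry of 5-methylcyclohexane-1,3-dione 13 lets either carbonyl carbon become C4a.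

## Retrosynthesis

**22 from 21.** Three O–benzyl bonds (at C3, C4' and C6') are cut last. Benzyl is preferred to silyl or acyl protection because it survives lithium amides, methoxide, palladium coupling and carbonate alkylations, and it leaves under neutral hydrogenolysis that spares the two methyl ethers. The precursor 21 has a single free phenol (C8–OH). The forward step must remove three benzyl groups without reducing a naphthalene ring.

**21 from 19 (through 20).** Two hydrogens are returned to C5/C6/C7, so that ring A2 becomes the C8 tetralone 19. Keeping ring A2 aromatic throughout would leave three phenols on half A to be differentiated and would remove the unique nucleophilicity of C8a. The precursor differs only in oxidation level. The forward reaction must dehydrogenate a ketone to an enone that tautomerises to the naphthol, through silyl enol ether 20, without touching benzyl ethers.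

**19 from 18 from 17.** The O–CH3 bond at C1 and the O–benzyl bond at C3 are cut in turn. The order rests on chelation: in 17 the C1 hydroxyl is hydrogen-bonded to the C8 ketone and the C3 hydroxyl is free. The free one is therefore benzylated first (18) and the chelated one methylated second (19). Methylating first would put the methyl group on C3. The precursor 17 is the plain resorcinol; the forward steps only need the usual selectivity of 2,4-dihydroxyaryl ketones.

**17 from 16.** The C1–C8a bond is cut, which opens ring A1 to a methyl 3-oxobutanoate chain on C4 of a 3-substituted 5-methylcyclohex-2-enone. Neighbouring cuts (C4–C4a, or the biaryl bond itself) would require a Friedel–Crafts or cross-coupling event at a crowded aromatic carbon. This cut uses the one position that is nucleophilic by constitution. The precursor 16 has one ring fewer and no aromatic ring A1. The forward reaction is a vinylogous, aromatising Claisen condensation.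

**16 from 12 and 14.** The C4–C4a bond is cut between the benzylic carbon of β-keto ester 12 (used as its dianion 15) and chloroenone 14, made from dione 13. A chloroenone is chosen over an alkoxyenone because addition of a stabilised, hindered carbanion to a vinylogous ester carbonyl is reversible, whereas loss of chloride is not. Because 13 is symmetric, conjugate addition–elimination and carbonyl addition followed by acid lead to the same enone. The precursors are a linear keto ester and a one-step enone. The forward step needs γ-selective C–C bond formation by the dianion.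

**12 from 10 (through 11), 9 and 8.** The C2–C3 bond is cut by a two-carbon homologation of acid 10 through the acylated dioxanedione 11. The C1'–CH2 bond is cut by coupling bromide 8 with a zinc ester enolate to give ester 9. Homologation before the union with 14 avoids a vinylogous β-keto acid that could lose CO2. The precursor 8 is a plain aryl bromide. The coupling must tolerate a di-ortho-substituted, electron-rich bromide.

**8 from 7 from 6.** The C1'–Br bond and the C4' O–benzyl bond are cut. Bromination of 7 is expected at C1', which is para to the C4' benzyloxy group, ortho to the methyl group and an α-position. The C5' methoxy group is pushed out of conjugation by its two neighbours and should not direct to C8'. The precursor 6 is a simple naphthol.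

**6 from 2 and 4.** Ring B1 is cut at C4a'–C4' and C8a'–C1' into an aryne from bromide 2 and the dienolate 5 of amide 4. This places the new hydroxyl peri to the methoxy group by the known polarisation of 3-alkoxyarynes, which an acylative ring closure of a 3,4-dialkoxyphenyl precursor would not do without a blocking group. Bromide 2 and amide 4 are each one step from commercial 1 and 3.

## Roads not taken

**Alternative 1:** Ring A1 is cut at C2–C3 and C4–C4a into the fused 5-acyl-2-pyrone A1 (4-methoxy-7-methyl-7,8-dihydro-2H-chromene-2,5(6H)-dione) and the triisopropylsilyl ynol ether of half B, A2. Forward, an inverse-demand Diels–Alder addition followed by loss of CO2 from the bridged lactone would give tetralone A3 with C1–OMe and C3–OSi already differentiated.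
- Merits: it is convergent and neutral, it spares the benzylation and methylation steps, and it is probably a few steps shorter overall. In this respect it is better than the chosen plan.
- Weak points: A2 is an ynol ether carrying a di-ortho-substituted aryl group and must bond through that carbon to the fully substituted C4a of A1. The pyrone is deactivated as a diene by its 6-alkyl group, so Lewis-acid activation that an ynol silyl ether tolerates poorly would be needed.
- Comparison: the chosen plan sets against this a C4–C4a bond made at an sp3 carbon by enolate chemistry and a ring closure with no intermolecular steric demand.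

**Alternative 2:** Ring B1 is cut at C1'–C2' and C3'–C4'. The C3 anion of the 3-arylphthalide A4 (aryl = tribenzylated half A) would add to methyl (E)-but-2-enoate A5, the ester enolate would attack the lactone carbonyl, and acid dehydration would give naphthoate A6.
- Merits: ring B1 is formed aromatic, both methyl ethers are in place before the annulation, and the biaryl bond again arises at an sp3 carbon.
- Weak points: the Michael addition creates a quaternary carbon from a diarylmethyl-type anion next to the methyl-bearing β-carbon and is prone to reversal. A6 carries an ester at C3' that must be hydrolysed and decarboxylated. A4 requires a complete, separately built and protected half A, which is the harder half.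
- Comparison: this road avoids the late dehydrogenation that the chosen plan needs. The chosen plan answers with no superfluous carbon to excise and with half A built directly on the coupling carbon.

**Alternative 3:** Ring A2 is cut at C4a–C5 and C8–C8a. The aryne generated from the ortho-silylaryl triflate A7 across C4a–C8a of a ring-A1 biaryl would add the ketene acetal diene A8, and loss of methanol and the silyl group would give A9, which is identical with 21.
- Merits: it reaches 21 at the aromatic level with C8–OH free, so that neither a dehydrogenation nor the C1/C3 differentiation is needed; this is a real advantage.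
- Weak points: the aryne is flanked by C1–OMe and by the bulky half B at C4. The methoxy group directs the nucleophilic diene terminus to C4a, exactly where the aryl group blocks it, so regiochemistry and rate are in conflict. A7 is a hexasubstituted benzene whose tetra-ortho-substituted biaryl bond must first be made by cross-coupling, the very problem the chosen plan avoids.
- Comparison: the chosen plan uses the same aryne logic in step 3, but on ring B, where only the methoxy group flanks the aryne.

Key step: step 11

## Route

Step 1
Reactants: 1 4-bromo-2-methoxyphenol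
Product: 2 1-(benzyloxy)-4-bromo-2-methoxybenzene
Conditions: BnBr, K2CO3, DMF, rt
Reagents that add atoms: benzyl bromide, BrCc1ccccc1
Why: Williamson etherification of the phenol; the benzyl ether should survive every later base and is removed only in step 15.

Step 2
Reactants: 3 3-methylbut-2-enoyl chloride
Product: 4 N,N-diethyl-3-methylbut-2-enamide
Conditions: Et2NH (2.2 equiv), CH2Cl2, 0 °C
Reagents that add atoms: diethylamine, CCNCC
Why: Acylation of the amine by the acid chloride (Schotten–Baumann type); the second equivalent of amine takes up HCl.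

Step 3
Reactants: 2 1-(benzyloxy)-4-bromo-2-methoxybenzene; 4 N,N-diethyl-3-methylbut-2-enamide
Product: 6 7-(benzyloxy)-8-methoxy-3-methylnaphthalen-1-ol, via lithium dienolate 5 (not isolated)
Conditions: 4 (2 equiv), LiN(iPr)2 (4 equiv), THF, −78 °C; then 2, −78 °C to rt; 1 M HCl
Reagents that add atoms: none
Why: Aryne–dienolate annulation: LiN(iPr)2 forms 5 and removes the proton of 2 between Br and OMe, and loss of LiBr gives the 3-alkoxyaryne. The γ-carbon of 5 adds at the aryne carbon remote from OMe, the aryllithium formed next to OMe acylates on the amide, and the 4H-naphthalenone tautomerises, so the new hydroxyl ends peri to the methoxy group.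

Step 4
Reactants: 6 7-(benzyloxy)-8-methoxy-3-methylnaphthalen-1-ol
Product: 7 1,7-bis(benzyloxy)-8-methoxy-3-methylnaphthalene
Conditions: BnBr, K2CO3, DMF, 60 °C
Reagents that add atoms: benzyl bromide, BrCc1ccccc1
Why: Williamson etherification; warming is planned because the naphthol is hydrogen-bonded to the peri methoxy oxygen.

Step 5
Reactants: 7 1,7-bis(benzyloxy)-8-methoxy-3-methylnaphthalene
Product: 8 4,6-bis(benzyloxy)-1-bromo-5-methoxy-2-methylnaphthalene
Conditions: NBS (1.05 equiv), MeCN, 0 °C, dark
Reagents that add atoms: N-bromosuccinimide, O=C1CCC(=O)N1Br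
Why: Electrophilic aromatic bromination; C1' is an α-position para to the conjugated C4' benzyloxy group and ortho to the methyl group, whereas the C5' methoxy group is twisted out of conjugation by its two neighbours and should not activate C8'.

Step 6
Reactants: 8 4,6-bis(benzyloxy)-1-bromo-5-methoxy-2-methylnaphthalene
Product: 9 ethyl 2-[4,6-bis(benzyloxy)-5-methoxy-2-methylnaphthalen-1-yl]acetate
Conditions: BrZnCH2CO2Et (from BrCH2CO2Et, Zn, THF), Pd2(dba)3 (2.5 mol %), XPhos (10 mol %), THF, 65 °C
Reagents that add atoms: ethyl bromoacetate (as its zinc reagent), CCOC(=O)CBr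
Why: Negishi-type coupling of an aryl bromide with a Reformatsky reagent (palladium-catalysed arylation of a zinc ester enolate); the bulky biarylphosphine is chosen for the di-ortho-substituted, electron-rich bromide and the neutral zinc enolate leaves the ethers alone.

Step 7
Reactants: 9 ethyl 2-(ArB)acetate
Product: 10 2-[4,6-bis(benzyloxy)-5-methoxy-2-methylnaphthalen-1-yl]acetic acid
Conditions: LiOH·H2O, THF/MeOH/H2O, 50 °C; then 1 M HCl
Reagents that add atoms: lithium hydroxide, [Li+].[OH-]
Why: Saponification of an unhindered CH2-bound ester; ethers are inert.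

Step 8
Reactants: 10 2-(ArB)acetic acid
Product: 12 methyl 4-[4,6-bis(benzyloxy)-5-methoxy-2-methylnaphthalen-1-yl]-3-oxobutanoate, via acyl Meldrum's acid 11 (not isolated)
Conditions: Meldrum's acid, EDC·HCl, DMAP, CH2Cl2, 0 °C to rt; then MeOH, reflux
Reagents that add atoms: Meldrum's acid, CC1(C)OC(=O)CC(=O)O1; methanol, CO
Why: Carbodiimide acylation of Meldrum's acid followed by methanolysis of 11 through the acylketene with loss of acetone and CO2, the standard homologation of an arylacetic acid to a β-keto ester.

Step 9
Reactants: 13 5-methylcyclohexane-1,3-dione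
Product: 14 3-chloro-5-methylcyclohex-2-en-1-one (racemic)
Conditions: (COCl)2, DMF (cat.), CH2Cl2, 0 °C to rt
Reagents that add atoms: oxalyl chloride, O=C(Cl)C(Cl)=O
Why: Conversion of the enolised dione into its vinylogous acid chloride; the two carbonyls of 13 are equivalent by symmetry, so a single chloroenone can form.

Step 10
Reactants: 12 methyl 4-(ArB)-3-oxobutanoate; 14 3-chloro-5-methylcyclohex-2-en-1-one
Product: 16 methyl 4-[4,6-bis(benzyloxy)-5-methoxy-2-methylnaphthalen-1-yl]-4-(5-methyl-3-oxocyclohex-1-en-1-yl)-3-oxobutanoate (diastereomer mixture), via dilithium dianion 15 (not isolated)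
Conditions: 12 (2 equiv), LiN(iPr)2 (4.2 equiv), THF, −78 to 0 °C; then 14 (1 equiv), −78 to 0 °C; 1 M HCl
Reagents that add atoms: none
Why: γ-Selective reaction of a β-keto ester dianion with a vinylogous acid chloride: conjugate addition and irreversible loss of chloride join C4 to C4a, and a carbonyl adduct would give the same enone on acid work-up because of the symmetry of 13. The product is more acidic than 12 and quenches one equivalent of 15, hence the twofold amount of 12, the excess of which should be recoverable; no stereocontrol is needed.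

Step 11
Reactants: 16 methyl 4-(ArB)-4-(5-methyl-3-oxocyclohex-1-en-1-yl)-3-oxobutanoate
Product: 17 5-[4,6-bis(benzyloxy)-5-methoxy-2-methylnaphthalen-1-yl]-6,8-dihydroxy-3-methyl-3,4-dihydronaphthalen-1(2H)-one (racemic; both atropodiastereomers)
Conditions: NaOMe (4 equiv), MeOH, 0 °C to reflux; then 1 M HCl
Reagents that add atoms: none
Why: Methanolic NaOMe equilibrates the anions of 16, among them the one formed by loss of the C4 proton, which is α to the C3 ketone and γ to the ring enone and places charge on O3, C4, C8a and O8. Its C8a terminus adds to the ester carbonyl C1, methoxide leaves, and the C8a–H now lying between the C1 and C8 carbonyls enolises, so ring A1 becomes a resorcinolate; the closest known reaction is the aromatising intramolecular Claisen condensation of 3,5-dioxoalkanoates to resorcinols, run here through a cyclohexenone dienolate. Ring A1 closes as a six-membered ring in the 6-(enolendo)-exo-trig mode. No stereocentre is formed: C4 becomes sp2, C6 stays racemic, and the hindered C4–C1' axis gives two atropodiastereomers that converge in step 14. The step needs site selectivity among the nucleophilic positions C2, C4/C8a, C5 and C7 and the electrophilic carbons C1, C3 and C8. The substrate secures it because the saturated C5 methylene carries none of the charge of the C4-derived anion, so closure on the C5 side of C4a is not available, and because aldol addition of the C2 enolate to C8 would give a bicyclo[3.3.1]nonene with a bridgehead double bond and reverts. Aromatisation is irreversible and drains these equilibria, while attack of methoxide on the ester is degenerate. C1–OH emerges hydrogen-bonded to the C8 ketone and C3–OH free, which prepares steps 12 and 13.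

Step 12
Reactants: 17 5-(ArB)-6,8-dihydroxy-3-methyl-3,4-dihydronaphthalen-1(2H)-one
Product: 18 6-(benzyloxy)-5-[4,6-bis(benzyloxy)-5-methoxy-2-methylnaphthalen-1-yl]-8-hydroxy-3-methyl-3,4-dihydronaphthalen-1(2H)-one
Conditions: BnBr (1.1 equiv), K2CO3, acetone, 40 °C
Reagents that add atoms: benzyl bromide, BrCc1ccccc1
Why: Chemoselective Williamson etherification: the C3 hydroxyl, para to the ketone, is the more acidic and is free, while the C1 hydroxyl is held in a hydrogen bond to the C8 carbonyl, as in 2,4-dihydroxyaryl ketones.

Step 13
Reactants: 18 6-(benzyloxy)-5-(ArB)-8-hydroxy-3-methyl-3,4-dihydronaphthalen-1(2H)-one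
Product: 19 6-(benzyloxy)-5-[4,6-bis(benzyloxy)-5-methoxy-2-methylnaphthalen-1-yl]-8-methoxy-3-methyl-3,4-dihydronaphthalen-1(2H)-one
Conditions: MeI (excess), K2CO3, DMF, 50 °C
Reagents that add atoms: iodomethane, CI
Why: Williamson methylation of the chelated phenol under more forcing conditions; carbonate is too weak to enolise the ketone, so C-methylation at C7 is not expected.

Step 14
Reactants: 19 6-(benzyloxy)-5-(ArB)-8-methoxy-3-methyl-3,4-dihydronaphthalen-1(2H)-one
Product: 21 6-(benzyloxy)-5-[4,6-bis(benzyloxy)-5-methoxy-2-methylnaphthalen-1-yl]-8-methoxy-3-methylnaphthalen-1-ol, via trimethylsilyl enol ether 20 (not isolated)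
Conditions: TMSOTf, Et3N, CH2Cl2, 0 °C; then Pd(OAc)2 (1.1 equiv), MeCN, rt
Reagents that add atoms: none
Why: Soft enolisation gives 20 at the only enolisable position (C7), and Saegusa–Ito oxidation (β-hydride elimination of the C6 hydrogen from the palladium enolate) gives the C6–C7 enone, which tautomerises at once to the naphthol. The C6 stereocentre and with it the diastereomer mixture disappear.

Step 15
Reactants: 21 6-(benzyloxy)-5-(ArB)-8-methoxy-3-methylnaphthalen-1-ol
Product: 22 5-(4,6-dihydroxy-5-methoxy-2-methylnaphthalen-1-yl)-8-methoxy-3-methylnaphthalene-1,6-diol (target, racemic at the axis)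
Conditions: H2 (1 atm), 10% Pd/C, EtOAc/MeOH, rt; work-up under argon
Reagents that add atoms: none
Why: Hydrogenolysis of three aryl benzyl ethers over palladium under neutral conditions; the naphthalene rings and the methyl ethers should be inert, and exclusion of air protects the polyphenol.

## Compound list

1 | 4-bromo-2-methoxyphenol | COc1cc(Br)ccc1O | starting material
2 | 1-(benzyloxy)-4-bromo-2-methoxybenzene | COc1cc(Br)ccc1OCc1ccccc1 | intermediate
3 | 3-methylbut-2-enoyl chloride | CC(C)=CC(Cl)=O | starting material
4 | N,N-diethyl-3-methylbut-2-enamide | CCN(CC)C(=O)C=C(C)C | intermediate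
5 | lithium 1-(diethylamino)-3-methylbuta-1,3-dien-1-olate | [Li+].CCN(CC)C([O-])=CC(C)=C | intermediate (not isolated)
6 | 7-(benzyloxy)-8-methoxy-3-methylnaphthalen-1-ol | Cc1cc(O)c2c(OC)c(OCc3ccccc3)ccc2c1 | intermediate
7 | 1,7-bis(benzyloxy)-8-methoxy-3-methylnaphthalene | Cc1cc(OCc2ccccc2)c2c(OC)c(OCc3ccccc3)ccc2c1 | intermediate
8 | 4,6-bis(benzyloxy)-1-bromo-5-methoxy-2-methylnaphthalene | Cc1cc(OCc2ccccc2)c2c(OC)c(OCc3ccccc3)ccc2c1Br | intermediate
9 | ethyl 2-[4,6-bis(benzyloxy)-5-methoxy-2-methylnaphthalen-1-yl]acetate | CCOC(=O)Cc1c(C)cc(OCc2ccccc2)c2c(OC)c(OCc3ccccc3)ccc12 | intermediate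
10 | 2-[4,6-bis(benzyloxy)-5-methoxy-2-methylnaphthalen-1-yl]acetic acid | OC(=O)Cc1c(C)cc(OCc2ccccc2)c2c(OC)c(OCc3ccccc3)ccc12 | intermediate
11 | 5-{2-[4,6-bis(benzyloxy)-5-methoxy-2-methylnaphthalen-1-yl]-1-hydroxyethylidene}-2,2-dimethyl-1,3-dioxane-4,6-dione | CC1(C)OC(=O)C(=C(O)Cc2c(C)cc(OCc3ccccc3)c3c(OC)c(OCc4ccccc4)ccc23)C(=O)O1 | intermediate (not isolated)
12 | methyl 4-[4,6-bis(benzyloxy)-5-methoxy-2-methylnaphthalen-1-yl]-3-oxobutanoate | COC(=O)CC(=O)Cc1c(C)cc(OCc2ccccc2)c2c(OC)c(OCc3ccccc3)ccc12 | intermediate
13 | 5-methylcyclohexane-1,3-dione | CC1CC(=O)CC(=O)C1 | starting material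
14 | 3-chloro-5-methylcyclohex-2-en-1-one (racemic) | CC1CC(Cl)=CC(=O)C1 | intermediate
15 | dilithium 4-[4,6-bis(benzyloxy)-5-methoxy-2-methylnaphthalen-1-yl]-1-methoxybuta-1,3-diene-1,3-diolate | [Li+].[Li+].COC([O-])=CC([O-])=Cc1c(C)cc(OCc2ccccc2)c2c(OC)c(OCc3ccccc3)ccc12 | intermediate (not isolated)
16 | methyl 4-[4,6-bis(benzyloxy)-5-methoxy-2-methylnaphthalen-1-yl]-4-(5-methyl-3-oxocyclohex-1-en-1-yl)-3-oxobutanoate (diastereomer mixture, racemic) | COC(=O)CC(=O)C(C1=CC(=O)CC(C)C1)c1c(C)cc(OCc2ccccc2)c2c(OC)c(OCc3ccccc3)ccc12 | intermediate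
17 | 5-[4,6-bis(benzyloxy)-5-methoxy-2-methylnaphthalen-1-yl]-6,8-dihydroxy-3-methyl-3,4-dihydronaphthalen-1(2H)-one (racemic, both atropodiastereomers) | Oc1cc(O)c(-c2c(C)cc(OCc3ccccc3)c3c(OC)c(OCc4ccccc4)ccc23)c2CC(C)CC(=O)c12 | intermediate
18 | 6-(benzyloxy)-5-[4,6-bis(benzyloxy)-5-methoxy-2-methylnaphthalen-1-yl]-8-hydroxy-3-methyl-3,4-dihydronaphthalen-1(2H)-one (racemic, both atropodiastereomers) | Oc1cc(OCc2ccccc2)c(-c2c(C)cc(OCc3ccccc3)c3c(OC)c(OCc4ccccc4)ccc23)c2CC(C)CC(=O)c12 | intermediate
19 | 6-(benzyloxy)-5-[4,6-bis(benzyloxy)-5-methoxy-2-methylnaphthalen-1-yl]-8-methoxy-3-methyl-3,4-dihydronaphthalen-1(2H)-one (racemic, both atropodiastereomers) | COc1cc(OCc2ccccc2)c(-c2c(C)cc(OCc3ccccc3)c3c(OC)c(OCc4ccccc4)ccc23)c2CC(C)CC(=O)c12 | intermediate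
20 | {[6-(benzyloxy)-5-[4,6-bis(benzyloxy)-5-methoxy-2-methylnaphthalen-1-yl]-8-methoxy-3-methyl-3,4-dihydronaphthalen-1-yl]oxy}trimethylsilane | COc1cc(OCc2ccccc2)c(-c2c(C)cc(OCc3ccccc3)c3c(OC)c(OCc4ccccc4)ccc23)c2CC(C)C=C(O[Si](C)(C)C)c12 | intermediate (not isolated)
21 | 6-(benzyloxy)-5-[4,6-bis(benzyloxy)-5-methoxy-2-methylnaphthalen-1-yl]-8-methoxy-3-methylnaphthalen-1-ol (racemic at the axis) | COc1cc(OCc2ccccc2)c(-c2c(C)cc(OCc3ccccc3)c3c(OC)c(OCc4ccccc4)ccc23)c2cc(C)cc(O)c12 | intermediate
22 | 5-(4,6-dihydroxy-5-methoxy-2-methylnaphthalen-1-yl)-8-methoxy-3-methylnaphthalene-1,6-diol (racemic at the axis) | COc1cc(O)c(-c2c(C)cc(O)c3c(OC)c(O)ccc23)c2cc(C)cc(O)c12 | target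

## Step count and least certain steps

Total: 15 steps. Longest linear sequence: 13 steps (1 → 2 → 6 → 7 → 8 → 9 → 10 → 12 → 16 → 17 → 18 → 19 → 21 → 22); steps 2 and 9 are one-step side branches.

**Key step (step 11).** The most likely failures are retro-Claisen cleavage of the C3–C4 bond by methoxide (the C4 carbanion is a good leaving group), and a slow closure next to the bulky aryl group while the ester rests as its unreactive C2 enolate. The fallback keeps the C1–C8a closure but runs it thermally; it leaves the route at 11 and returns at 17. Compound 11 is heated with acetone in toluene to give 6-{[4,6-bis(benzyloxy)-5-methoxy-2-methylnaphthalen-1-yl]methyl}-2,2-dimethyl-4H-1,3-dioxin-4-one F1 (capture of the acylketene by acetone). F1 is deprotonated at its benzylic carbon with LiN(iPr)2 and joined to 14 to give 6-{[4,6-bis(benzyloxy)-5-methoxy-2-methylnaphthalen-1-yl](5-methyl-3-oxocyclohex-1-en-1-yl)methyl}-2,2-dimethyl-4H-1,3-dioxin-4-one F2. Heating F2 in toluene at 110 °C expels acetone, and the acylketene, as its C3 dienol, should close C1–C8a by 6π-electrocyclisation and tautomerise to 17, with neither methoxide nor a C2 enolate present.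

**Step 10.** The hindered, delocalised γ-carbanion of 15 may act as a base toward 14 (self-condensation of the chloroenone) in place of forming the C4–C4a bond, and product anions may react further with 14. The fallback sets out from acid 10 and returns at 16, changing the order of bond formation. The dilithium enediolate of 10 (2 equiv LiN(iPr)2), a harder and more reactive carbon nucleophile, is added to 14 to give 2-[4,6-bis(benzyloxy)-5-methoxy-2-methylnaphthalen-1-yl]-2-(5-methyl-3-oxocyclohex-1-en-1-yl)acetic acid F3. F3 is activated with carbonyldiimidazole at room temperature to the acyl imidazole 2-[4,6-bis(benzyloxy)-5-methoxy-2-methylnaphthalen-1-yl]-1-(1H-imidazol-1-yl)-2-(5-methyl-3-oxocyclohex-1-en-1-yl)ethan-1-one F4. F4 is homologated with Mg(O2CCH2CO2Me)2 to 16.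

**Step 3.** Lithium amides may add to the aryne, and dehydrohalogenation may occur partly in the other sense; either would erode the supply of 6. The fallback is an acylative benzannulation with a blocking bromine. It does not draw on 2 or 4 but starts from commercial 4-(benzyloxy)-3-methoxybenzaldehyde F5 and rejoins the route at 6.
- Bromination of F5 (Br2, NaOAc, AcOH) para to the methoxy group gives 4-(benzyloxy)-2-bromo-5-methoxybenzaldehyde F6.
- Wittig reaction of F6 with the ylide of (2-carboxy-1-methylethyl)triphenylphosphonium bromide gives 4-[4-(benzyloxy)-2-bromo-5-methoxyphenyl]-3-methylbut-3-enoic acid F7.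
- Ac2O/NaOAc at reflux closes the ring at the only free ortho position, next to the methoxy group, and gives 7-(benzyloxy)-5-bromo-8-methoxy-3-methylnaphthalen-1-yl acetate F8.
- K2CO3/MeOH gives 7-(benzyloxy)-5-bromo-8-methoxy-3-methylnaphthalen-1-ol F9.
- Bromine–lithium exchange on F9 (n-BuLi, THF, −78 °C) and protonation deliver 6.

**Step 6.** Transmetalation and reductive elimination at the di-ortho-substituted carbon may be slow, so that protodebromination of 8 takes over. The fallback leaves at 8 and returns at 10, bypassing 9. Bromine–lithium exchange (n-BuLi, THF, −78 °C) and DMF give 4,6-bis(benzyloxy)-5-methoxy-2-methylnaphthalene-1-carbaldehyde F10. Reductive cyanation of F10 with tosylmethyl isocyanide (KOt-Bu, DME, then MeOH; van Leusen reaction) gives 2-[4,6-bis(benzyloxy)-5-methoxy-2-methylnaphthalen-1-yl]acetonitrile F11. Hydrolysis of F11 with KOH in aqueous ethanol at reflux gives 10.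

**Step 14.** β-Hydride elimination requires the single C6 hydrogen syn to palladium and may stall, and divalent palladium may over-oxidise the electron-rich naphthol as it forms. The fallback leaves at 20 and returns at 21 by halogenation and elimination. Silyl enol ether 20 is treated with N-bromosuccinimide in THF at −78 °C to give 6-(benzyloxy)-5-[4,6-bis(benzyloxy)-5-methoxy-2-methylnaphthalen-1-yl]-2-bromo-8-methoxy-3-methyl-3,4-dihydronaphthalen-1(2H)-one F12. Dehydrobromination of F12 with Li2CO3/LiBr in DMF at 120 °C and tautomerisation give 21.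

## Further compounds

F1 | step 11 | 6-{[4,6-bis(benzyloxy)-5-methoxy-2-methylnaphthalen-1-yl]methyl}-2,2-dimethyl-4H-1,3-dioxin-4-one | CC1(C)OC(=O)C=C(Cc2c(C)cc(OCc3ccccc3)c3c(OC)c(OCc4ccccc4)ccc23)O1
F2 | step 11 | 6-{[4,6-bis(benzyloxy)-5-methoxy-2-methylnaphthalen-1-yl](5-methyl-3-oxocyclohex-1-en-1-yl)methyl}-2,2-dimethyl-4H-1,3-dioxin-4-one | CC1(C)OC(=O)C=C(C(C2=CC(=O)CC(C)C2)c2c(C)cc(OCc3ccccc3)c3c(OC)c(OCc4ccccc4)ccc23)O1
F3 | step 10 | 2-[4,6-bis(benzyloxy)-5-methoxy-2-methylnaphthalen-1-yl]-2-(5-methyl-3-oxocyclohex-1-en-1-yl)acetic acid | OC(=O)C(C1=CC(=O)CC(C)C1)c1c(C)cc(OCc2ccccc2)c2c(OC)c(OCc3ccccc3)ccc12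
F4 | step 10 | 2-[4,6-bis(benzyloxy)-5-methoxy-2-methylnaphthalen-1-yl]-1-(1H-imidazol-1-yl)-2-(5-methyl-3-oxocyclohex-1-en-1-yl)ethan-1-one | O=C(C(C1=CC(=O)CC(C)C1)c1c(C)cc(OCc2ccccc2)c2c(OC)c(OCc3ccccc3)ccc12)n1ccnc1
F5 | step 3 | 4-(benzyloxy)-3-methoxybenzaldehyde | COc1cc(C=O)ccc1OCc1ccccc1
F6 | step 3 | 4-(benzyloxy)-2-bromo-5-methoxybenzaldehyde | COc1cc(C=O)c(Br)cc1OCc1ccccc1
F7 | step 3 | 4-[4-(benzyloxy)-2-bromo-5-methoxyphenyl]-3-methylbut-3-enoic acid (E/Z mixture) | COc1cc(C=C(C)CC(O)=O)c(Br)cc1OCc1ccccc1
F8 | step 3 | 7-(benzyloxy)-5-bromo-8-methoxy-3-methylnaphthalen-1-yl acetate | CC(=O)Oc1cc(C)cc2c(Br)cc(OCc3ccccc3)c(OC)c12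
F9 | step 3 | 7-(benzyloxy)-5-bromo-8-methoxy-3-methylnaphthalen-1-ol | Cc1cc(O)c2c(OC)c(OCc3ccccc3)cc(Br)c2c1
F10 | step 6 | 4,6-bis(benzyloxy)-5-methoxy-2-methylnaphthalene-1-carbaldehyde | O=Cc1c(C)cc(OCc2ccccc2)c2c(OC)c(OCc3ccccc3)ccc12
F11 | step 6 | 2-[4,6-bis(benzyloxy)-5-methoxy-2-methylnaphthalen-1-yl]acetonitrile | N#CCc1c(C)cc(OCc2ccccc2)c2c(OC)c(OCc3ccccc3)ccc12
F12 | step 14 | 6-(benzyloxy)-5-[4,6-bis(benzyloxy)-5-methoxy-2-methylnaphthalen-1-yl]-2-bromo-8-methoxy-3-methyl-3,4-dihydronaphthalen-1(2H)-one | COc1cc(OCc2ccccc2)c(-c2c(C)cc(OCc3ccccc3)c3c(OC)c(OCc4ccccc4)ccc23)c2CC(C)C(Br)C(=O)c12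
A1 | alternative 1 | 4-methoxy-7-methyl-7,8-dihydro-2H-chromene-2,5(6H)-dione | COC1=CC(=O)OC2=C1C(=O)CC(C)C2
A2 | alternative 1 | ({[4,6-bis(benzyloxy)-5-methoxy-2-methylnaphthalen-1-yl]ethynyl}oxy)tri(propan-2-yl)silane | CC(C)[Si](OC#Cc1c(C)cc(OCc2ccccc2)c2c(OC)c(OCc3ccccc3)ccc12)(C(C)C)C(C)C
A3 | alternative 1 | 5-[4,6-bis(benzyloxy)-5-methoxy-2-methylnaphthalen-1-yl]-8-methoxy-3-methyl-6-{[tri(propan-2-yl)silyl]oxy}-3,4-dihydronaphthalen-1(2H)-one | COc1cc(O[Si](C(C)C)(C(C)C)C(C)C)c(-c2c(C)cc(OCc3ccccc3)c3c(OC)c(OCc4ccccc4)ccc23)c2CC(C)CC(=O)c12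
A4 | alternative 2 | 6-(benzyloxy)-3-[2,5-bis(benzyloxy)-4-methoxy-7-methylnaphthalen-1-yl]-7-methoxy-2-benzofuran-1(3H)-one | COc1c(OCc2ccccc2)ccc2c1C(=O)OC2c1c(OCc2ccccc2)cc(OC)c2c(OCc3ccccc3)cc(C)cc12
A5 | alternative 2 | methyl (E)-but-2-enoate | C/C=C/C(=O)OC
A6 | alternative 2 | methyl 7-(benzyloxy)-4-[2,5-bis(benzyloxy)-4-methoxy-7-methylnaphthalen-1-yl]-1-hydroxy-8-methoxy-3-methylnaphthalene-2-carboxylate | COC(=O)c1c(C)c(-c2c(OCc3ccccc3)cc(OC)c3c(OCc4ccccc4)cc(C)cc23)c2ccc(OCc3ccccc3)c(OC)c2c1O
A7 | alternative 3 | 3-(benzyloxy)-2-[4,6-bis(benzyloxy)-5-methoxy-2-methylnaphthalen-1-yl]-5-methoxy-6-(trimethylsilyl)phenyl trifluoromethanesulfonate | COc1cc(OCc2ccccc2)c(-c2c(C)cc(OCc3ccccc3)c3c(OC)c(OCc4ccccc4)ccc23)c(OS(=O)(=O)C(F)(F)F)c1[Si](C)(C)C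
A8 | alternative 3 | 1-methoxy-3-methyl-1-(trimethylsilyloxy)buta-1,3-diene | COC(=CC(C)=C)O[Si](C)(C)C
A9 | alternative 3 | 6-(benzyloxy)-5-[4,6-bis(benzyloxy)-5-methoxy-2-methylnaphthalen-1-yl]-8-methoxy-3-methylnaphthalen-1-ol | COc1cc(OCc2ccccc2)c(-c2c(C)cc(OCc3ccccc3)c3c(OC)c(OCc4ccccc4)ccc23)c2cc(C)cc(O)c12
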